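## The problem

Locants: ring A carbons C1'–C6' (C1' bears the carbonyl), enone carbons Cα and Cβ, geranyl carbons C1''–C10'', ring B unprimed.

Xanthoangelol F (15) has no stereocentre. Its only stereochemical elements are two E double bonds, the enone Cα=Cβ and C2''=C3'' of the geranyl chain, and neither can be set by the other. The difficulty sits in ring A, where four neighbouring carbons carry four different groups: the cinnamoyl carbonyl on C1', a free hydroxyl on C2', the geranyl chain on C3' and a methoxyl on C4'. C3' lies between two oxygen-bearing carbons and is the most hindered position of the ring. A finished resorcinol ketone offers a geranyl electrophile two ring carbons (C3', C5') and its oxygens, so decoration of a preformed ring must win one site out of several. The two ring A oxygens must also end up different. The molecule is fragile towards acid: the trisubstituted double bonds of the chain add nucleophiles or cyclise (the C2' hydroxyl can close a chroman onto C3''), any allyl cation loses the C2'' geometry, and the 2'-hydroxychalcone can close to the flavanone.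

The feature that opens the problem is the pattern of ring A. C2'(O)–C3'(geranyl)–C4'(O)–C5' has the carbon count and oxidation pattern of a 2-alkylated acetoacetate (ester carbon, α-carbon, ketone carbon, methyl). C1'–C6', with the acyl group on C1' and hydrogen on C6', corresponds to a terminal ynone. The acyl group is ortho to the oxygen on C2' and para to the oxygen on C4', which is the polarity match of a 1,3-dioxygenated diene with an acetylenic ketone. The chain can therefore be attached by enolate alkylation of an open chain, and ring A built around it.

## Retrosynthesis

**15 ⇒ 12 + 13.** The enone bond Cα=Cβ is cut (retro-Claisen–Schmidt) to give methyl ketone 12 and commercial 4-hydroxybenzaldehyde 13. The neighbouring cuts are worse. Cutting C1'–C(=O) would mean acylating a geranylated resorcinol ether under Lewis acid. Carrying the whole cinnamoyl unit through the ring construction would replace a purchased four-carbon ynone by a cross-conjugated enynone that takes several steps to make and offers the diene a second acceptor. The cut removes ring B and seven carbons and leaves every difficulty of the target in 12. The forward reaction must give the E-enone, which is the thermodynamic result of base-mediated dehydration, without acid.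

**12 ⇒ 8 + 9.** Ring A is taken apart at C1'–C2' and C5'–C6', with methanol added back across C2' and C5' (retro-aromatisation to adduct 10, which forms aryl silyl ether 11 on the way forward). C2'–C3'–C4'–C5' becomes vinylketene acetal diene 8: C2' is the ketene acetal carbon, C3' carries the geranyl group and C4' an enol ether methoxyl. C1'–C6' becomes but-3-yn-2-one 9. Against the neighbouring cut at C3'–C1'' (geranylation of a finished ring), this cut has no site problem at C3', because the chain is attached before the ring exists. The other ways of dividing the ring into a diene and a two-carbon unit put an oxygen on the dienophile or break the 1,3-relationship of the donors. The precursors are two open-chain compounds, one of them bought. The forward reaction must be a regioselective [4+2] cycloaddition at a fully substituted ketene acetal terminus, followed by an aromatisation that expels methanol and keeps the silyloxy group on C2', so that the two oxygens emerge already differentiated.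

**8 ⇒ 6 ⇒ 4.** Diene 8 is cut at its O–Si bond to lithium dienolate 7 of β-methoxy enoate 6, and 6 at the enol ether C–O bond to keto ester 4. This fixes, before the ring exists, which oxygen will be the methyl ether: the ketone carbon of 4 becomes C4'–OMe and the ester carbonyl becomes C2'–OH. The alternative of two silyl ethers would need a selective phenol methylation later. The precursor 4 is an ordinary β-keto ester. The forward reactions must be an enol ether formation that spares the chain, and a γ-deprotonation with O-silylation.

**4 ⇒ 1 + 2.** The C3'–C1'' bond of the target is cut as the Cα–CH2 bond of keto ester 4, which gives methyl acetoacetate 1 and geranyl bromide 2. The acetoacetate enolate has one nucleophilic carbon where the arene has several sites, and SN2 attack at the primary carbon of 2 keeps the E double bond that is bought with it. Both precursors are commercial. The forward reaction must be monoalkylation at carbon.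

## Roads not taken

Alternative 1: The obvious plan keeps ring A intact. After the same Claisen–Schmidt cut to 12 and 13, the C3'–C1'' bond is cut on the ring. The forward key step is alkylation of the phenoxide of commercial 1-(2-hydroxy-4-methoxyphenyl)ethan-1-one A1 with 2.
- The phenoxide is ambident: oxygen alkylation would give ether A2, and carbon alkylation is divided between C3' and the unhindered C5'. The crowded C3' is the least accessible site, so 12 would be the minor part of a mixture.
- Repair through a [3,3] shift of A2 fails on constitution. The Claisen rearrangement delivers the chain inverted, as the 3,7-dimethylocta-1,6-dien-3-yl compound A3. An acid-mediated 1,3-shift passes through the allyl cation and loses the C2'' geometry.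
- The chosen plan pays three more steps for 12 and receives a single constitution.

Alternative 2: Cut C3'–C1'' and C1'–C(=O) on a protected resorcinol and make both bonds by directed ortho-metalation. The bis(methoxymethyl) ether A4 of benzene-1,3-diol would be lithiated between its two acetals and coupled with 2 under copper catalysis to give A5. A second lithiation next to one acetal and acetylation would give ketone A6. Removal of both acetals, methylation of the unchelated C4' hydroxyl and the Claisen–Schmidt step would follow.
- The first metalation is regiochemically sound, but the second competes with the doubly activated benzylic and allylic CH2 (C1'') of A5.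
- Both acetals must be removed with acid while a free hydroxyl sits next to the C2''=C3'' bond, which invites chroman formation.
- The ring A oxygens must be differentiated afterwards. This makes at least seven steps of protection, decoration and deprotection against five.
- An unsymmetrical, shorter version is kept as the fallback for the key step.

Alternative 3: Ring A by a Danheiser benzannulation, cutting C2'–C3' and C4'–C5'. Ynol ether A7 would supply C3' with its geranyl group and C4' with its methoxyl. 4-Acetylcyclobut-2-en-1-one A8 would supply C2' (the ketene carbon, later the hydroxyl carbon), C5', C6' and C1' with the acetyl group. The forward key step is the cascade of 4π ring opening, [2+2] cycloaddition, 4π opening and 6π closure, and its regiochemistry is right.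
- The weakness is A8. The mapping forces the acyl group onto the sp3 carbon of a cyclobutenone with no substituent on its double bond, a strained β-dicarbonyl compound that should enolise and polymerise.
- The (2-acylvinyl)ketene formed from A8 can close through its own carbonyl oxygen to pyranone A9 before it meets A7.
- Both partners would need syntheses longer than the whole chosen route, whose two-carbon partner 9 is bought.

Key step: step 4

Remark on the chemistry: 4, 5, 10 and 14 are racemic and lose their stereocentre later, and the enol ether bond of 6 and the ketene acetal bond of 7 and 8 should form as E/Z mixtures that converge in step 4, so these bonds are written without configuration.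

Abbreviations: TsOH = p-toluenesulfonic acid; PPTS = pyridinium p-toluenesulfonate.

## Route

Step 1  
Reactants: 1 methyl acetoacetate (methyl 3-oxobutanoate); 2 geranyl bromide, (2E)-1-bromo-3,7-dimethylocta-2,6-diene  
Product: 4 methyl (4E)-2-acetyl-5,9-dimethyldeca-4,8-dienoate (methyl 2-geranylacetoacetate; racemic), via sodium enolate 3 (not isolated)  
Conditions: NaH, THF, 0 °C; then 2, 0 °C to rt (1 in slight excess)  
Reagents that add atoms: none  
Why: Acetoacetic ester alkylation: the soft, chelated sodium enolate 3 attacks the primary allylic carbon of 2 by SN2, so the chain is joined through C1'' only and the E double bond bought with 2 is not touched; a slight excess of 1 holds back dialkylation.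

Step 2  
Reactants: 4 methyl (4E)-2-acetyl-5,9-dimethyldeca-4,8-dienoate  
Product: 6 methyl (4E)-2-(1-methoxyethylidene)-5,9-dimethyldeca-4,8-dienoate (β-methoxy enoate), via dimethyl ketal 5 (not isolated)  
Conditions: HC(OMe)3, MeOH, cat. TsOH, rt to 45 °C; then 60 °C, reduced pressure (MeOH removed); Et3N quench  
Reagents that add atoms: trimethyl orthoformate, `COC(OC)OC`; methanol, `CO`  
Why: Orthoformate-driven ketalisation followed by acid-catalysed loss of methanol from ketal 5 into conjugation with the ester (enol ether formation from a β-keto ester), a path on which C-methylation is impossible. The isolated trisubstituted double bonds should survive a short exposure to catalytic sulfonic acid in anhydrous methanol, as they do when terpenoid ketones are ketalised; the enol ether geometry is of no consequence.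

Step 3  
Reactants: 6 methyl (4E)-2-(1-methoxyethylidene)-5,9-dimethyldeca-4,8-dienoate  
Product: 8 2-[(2E)-3,7-dimethylocta-2,6-dien-1-yl]-1,3-dimethoxy-1-[(trimethylsilyl)oxy]buta-1,3-diene, via lithium dienolate 7 (not isolated)  
Conditions: LiN(i-Pr)2, THF, −78 °C; then Me3SiCl, −78 °C to rt; pentane, filtration; used crude  
Reagents that add atoms: chlorotrimethylsilane, `C[Si](C)(C)Cl`  
Why: γ-Deprotonation of the vinylogous ester and O-silylation of the lithium dienolate, the standard preparation of 1,3-dialkoxy-1-silyloxybutadienes (vinylketene acetals). The methyl group on the enol ether carbon is the only carbonyl-activated C–H, so both isomers of 6 should give the same dienolate 7, and the hard silyl chloride reacts at oxygen.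

Step 4  
Reactants: 8 2-[(2E)-3,7-dimethylocta-2,6-dien-1-yl]-1,3-dimethoxy-1-[(trimethylsilyl)oxy]buta-1,3-diene; 9 but-3-yn-2-one  
Product: 12 1-{3-[(2E)-3,7-dimethylocta-2,6-dien-1-yl]-2-hydroxy-4-methoxyphenyl}ethan-1-one, via cycloadduct 10 (not isolated), via aryl silyl ether 11 (not isolated)  
Conditions: toluene, 0 °C to 40 °C; evaporation; then MeOH, cat. PPTS, rt  
Reagents that add atoms: none  
Why: Normal-demand Diels–Alder reaction with aromatisation: the donors on C1 and C3 of diene 8 place the largest HOMO coefficient on its CH2 terminus, which bonds to the unsubstituted β-carbon of ynone 9 while the ketene acetal carbon bonds to the α-carbon, either concertedly and asynchronously or through a vinylogous Mukaiyama–Michael addition and ring closure that leads to the same adduct 10. The closest known reaction type is the cycloaddition of 1,1,3-trioxygenated butadienes with acetylenic esters and ketones, which gives resorcinol derivatives after loss of an alcohol. Ring A is closed as a six-membered carbocycle by intermolecular [4+2] formation of the C1'–C2' and C5'–C6' bonds, with C1' and C6' from 9 and C2'–C5' from 8. No stereocentre survives, since the racemic ketal carbon of 10 becomes aromatic C2'. The step needs regioselectivity (acetyl next to the ketal carbon and para to the enol ether carbon), which the matched polarisation of both partners and the unhindered alkyne terminus should secure, and it needs the mixed ketal of 10 to lose methanol and not its silyloxy group. The latter should follow from ionisation at the more basic methoxy oxygen under PPTS in dry methanol, where a hemiketal formed by desilylation can only collapse to the carbonyl and enolise to the phenol, and where the enol ether that becomes C4'–OMe cannot be hydrolysed because no water is present. Aromatisation makes the sequence irreversible, and methanolysis of aryl silyl ether 11 frees the hydroxyl, which is then hydrogen-bonded to the acetyl group.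

Step 5  
Reactants: 12 1-{3-[(2E)-3,7-dimethylocta-2,6-dien-1-yl]-2-hydroxy-4-methoxyphenyl}ethan-1-one; 13 4-hydroxybenzaldehyde  
Product: 15 xanthoangelol F, (2E)-1-{3-[(2E)-3,7-dimethylocta-2,6-dien-1-yl]-2-hydroxy-4-methoxyphenyl}-3-(4-hydroxyphenyl)prop-2-en-1-one, via aldol adduct 14 (not isolated)  
Conditions: KOH (50% aq.), EtOH, rt to 40 °C; then cold 1 M HCl to pH 5  
Reagents that add atoms: none  
Why: Claisen–Schmidt condensation of a 2-hydroxyacetophenone with an unprotected hydroxybenzaldehyde in concentrated alkali, where aldol addition to 14 is followed by E1cB loss of water to the conjugated E-enone, the thermodynamic isomer. Excess base holds both phenols as phenoxides, which keeps the chalcone open, and the geranyl chain is inert to base.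

## Compound list

```
1 | methyl acetoacetate (methyl 3-oxobutanoate) | COC(=O)CC(C)=O | starting material
2 | geranyl bromide, (2E)-1-bromo-3,7-dimethylocta-2,6-diene | BrC/C=C(\C)CCC=C(C)C | starting material
3 | sodium (2Z)-4-methoxy-4-oxobut-2-en-2-olate (sodium enolate of 1) | [Na+].COC(=O)/C=C(/C)[O-] | intermediate
4 | methyl (4E)-2-acetyl-5,9-dimethyldeca-4,8-dienoate (racemic) | COC(=O)C(C/C=C(\C)CCC=C(C)C)C(C)=O | intermediate
5 | methyl (4E)-2-(1,1-dimethoxyethyl)-5,9-dimethyldeca-4,8-dienoate (racemic) | COC(=O)C(C/C=C(\C)CCC=C(C)C)C(C)(OC)OC | intermediate
6 | methyl (4E)-2-(1-methoxyethylidene)-5,9-dimethyldeca-4,8-dienoate (enol ether bond E/Z) | COC(=O)C(C/C=C(\C)CCC=C(C)C)=C(C)OC | intermediate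
7 | lithium 2-[(2E)-3,7-dimethylocta-2,6-dien-1-yl]-1,3-dimethoxybuta-1,3-dien-1-olate | [Li+].COC([O-])=C(C/C=C(\C)CCC=C(C)C)C(OC)=C | intermediate
8 | 2-[(2E)-3,7-dimethylocta-2,6-dien-1-yl]-1,3-dimethoxy-1-[(trimethylsilyl)oxy]buta-1,3-diene | COC(O[Si](C)(C)C)=C(C/C=C(\C)CCC=C(C)C)C(OC)=C | intermediate
9 | but-3-yn-2-one | CC(=O)C#C | starting material
10 | 1-{5-[(2E)-3,7-dimethylocta-2,6-dien-1-yl]-4,6-dimethoxy-6-[(trimethylsilyl)oxy]cyclohexa-1,4-dien-1-yl}ethan-1-one (racemic) | CC(=O)C1=CCC(OC)=C(C/C=C(\C)CCC=C(C)C)C1(OC)O[Si](C)(C)C | intermediate
11 | 1-{3-[(2E)-3,7-dimethylocta-2,6-dien-1-yl]-4-methoxy-2-[(trimethylsilyl)oxy]phenyl}ethan-1-one | CC(=O)c1ccc(OC)c(C/C=C(\C)CCC=C(C)C)c1O[Si](C)(C)C | intermediate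
12 | 1-{3-[(2E)-3,7-dimethylocta-2,6-dien-1-yl]-2-hydroxy-4-methoxyphenyl}ethan-1-one | CC(=O)c1ccc(OC)c(C/C=C(\C)CCC=C(C)C)c1O | intermediate
13 | 4-hydroxybenzaldehyde | O=Cc1ccc(O)cc1 | starting material
14 | 1-{3-[(2E)-3,7-dimethylocta-2,6-dien-1-yl]-2-hydroxy-4-methoxyphenyl}-3-hydroxy-3-(4-hydroxyphenyl)propan-1-one (racemic; present as its potassium phenoxide) | COc1ccc(C(=O)CC(O)c2ccc(O)cc2)c(O)c1C/C=C(\C)CCC=C(C)C | intermediate
15 | xanthoangelol F, (2E)-1-{3-[(2E)-3,7-dimethylocta-2,6-dien-1-yl]-2-hydroxy-4-methoxyphenyl}-3-(4-hydroxyphenyl)prop-2-en-1-one | COc1ccc(C(=O)/C=C/c2ccc(O)cc2)c(O)c1C/C=C(\C)CCC=C(C)C | target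
```

## Step count and weak points

Total step count: 5. Longest linear sequence: 5 (steps 1 to 5, from 1 and 2).

**Step 4 (key step).** The cycloaddition may be slow at the fully substituted ketene acetal terminus next to the geranyl group, which would give protonation of the diene or polymerisation of the ynone time to compete. The aromatisation may also expel the silyloxy group in place of methanol, which would leave the C2' oxygen methylated.

Fallback: the ring construction is given up for the decoration of an intact arene by two directed metalations. It sets out from geranyl bromide 2 and comes back at ketone 12.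
- 3-Methoxyphenol would be protected with chloromethyl methyl ether and i-Pr2NEt as 1-methoxy-3-(methoxymethoxy)benzene F1.
- Lithiation between the two oxygen substituents (n-BuLi, THF, 0 °C) and coupling with 2 under catalysis by CuBr·SMe2 should give 2-[(2E)-3,7-dimethylocta-2,6-dien-1-yl]-1-methoxy-3-(methoxymethoxy)benzene F2.
- A second lithiation (n-BuLi, TMEDA) directed by the acetal, the stronger director, and a quench with N-methoxy-N-methylacetamide would give 1-{3-[(2E)-3,7-dimethylocta-2,6-dien-1-yl]-4-methoxy-2-(methoxymethoxy)phenyl}ethan-1-one F3.
- Dilute HCl in methanol at room temperature would remove the acetal next to the carbonyl group and give 12.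

**Step 3.** Deprotonation may be incomplete for the enol ether isomer whose methyl group is remote from the ester, or stray to the allylic positions of the chain. Some C-silylation and hydrolysis of the ketene acetal on handling are also possible.

Fallback: the C4' oxygen is carried as a silyl ether and its methyl group is introduced last. It sets out from keto ester 4 and comes back at 12.
- Me3SiCl and Et3N would convert 4 into methyl (4E)-5,9-dimethyl-2-{1-[(trimethylsilyl)oxy]ethylidene}deca-4,8-dienoate F4.
- LiN(i-Pr)2 and Me3SiCl, the best-established diene preparation for 2-alkyl acetoacetates, would give 2-[(2E)-3,7-dimethylocta-2,6-dien-1-yl]-1-methoxy-1,3-bis[(trimethylsilyl)oxy]buta-1,3-diene F5.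
- Cycloaddition of F5 with 9 and the same methanolysis should give 1-{3-[(2E)-3,7-dimethylocta-2,6-dien-1-yl]-2,4-dihydroxyphenyl}ethan-1-one F6.
- Dimethyl sulfate and K2CO3 in acetone would methylate only the C4' hydroxyl, because the C2' hydroxyl is held in the hydrogen bond to the acetyl group, and give 12.

**Step 2.** Ketalisation of the α-branched ketone may be sluggish. Longer exposure to acid would allow addition of methanol to, or cyclisation of, the trisubstituted double bonds, and loss of methanol from the ketal may stay incomplete.

Fallback: the enol ether is made in the anionic manifold in place of the cationic one. It sets out from 4 and comes back at 6 without a new compound. The sodium enolate of 4 (NaH in N,N'-dimethylpropyleneurea) would be treated with dimethyl sulfate; a dissociated enolate and a hard electrophile favour O-alkylation, and no acid is present.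

**Step 5.** The aldol addition may be slow because the ketone reacts as a dianion and the aldehyde as a deactivated phenoxide. Retro-aldol cleavage, Cannizzaro disproportionation of the aldehyde and ring closure to the flavanone on acidification could then erode the conversion.

Fallback: the phenol of ring B is masked so that the aldehyde is a normal electrophile. It sets out from 13 (with 12) and comes back at 15.
- 13 with 3,4-dihydro-2H-pyran and cat. PPTS would give 4-(oxan-2-yloxy)benzaldehyde F7.
- Condensation of 12 with F7 (KOH, EtOH) should give (2E)-1-{3-[(2E)-3,7-dimethylocta-2,6-dien-1-yl]-2-hydroxy-4-methoxyphenyl}-3-[4-(oxan-2-yloxy)phenyl]prop-2-en-1-one F8.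
- PPTS in methanol at room temperature would remove the acetal and give 15 under conditions too mild for the chain.

## Further compounds

```
F1 | step 4 | 1-methoxy-3-(methoxymethoxy)benzene | COCOc1cccc(OC)c1
F2 | step 4 | 2-[(2E)-3,7-dimethylocta-2,6-dien-1-yl]-1-methoxy-3-(methoxymethoxy)benzene | COCOc1cccc(OC)c1C/C=C(\C)CCC=C(C)C
F3 | step 4 | 1-{3-[(2E)-3,7-dimethylocta-2,6-dien-1-yl]-4-methoxy-2-(methoxymethoxy)phenyl}ethan-1-one | COCOc1c(C(C)=O)ccc(OC)c1C/C=C(\C)CCC=C(C)C
F4 | step 3 | methyl (4E)-5,9-dimethyl-2-{1-[(trimethylsilyl)oxy]ethylidene}deca-4,8-dienoate | COC(=O)C(C/C=C(\C)CCC=C(C)C)=C(C)O[Si](C)(C)C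
F5 | step 3 | 2-[(2E)-3,7-dimethylocta-2,6-dien-1-yl]-1-methoxy-1,3-bis[(trimethylsilyl)oxy]buta-1,3-diene | COC(O[Si](C)(C)C)=C(C/C=C(\C)CCC=C(C)C)C(O[Si](C)(C)C)=C
F6 | step 3 | 1-{3-[(2E)-3,7-dimethylocta-2,6-dien-1-yl]-2,4-dihydroxyphenyl}ethan-1-one | CC(=O)c1ccc(O)c(C/C=C(\C)CCC=C(C)C)c1O
F0 | step 2 | none | none
F7 | step 5 | 4-(oxan-2-yloxy)benzaldehyde (racemic) | O=Cc1ccc(OC2CCCCO2)cc1
F8 | step 5 | (2E)-1-{3-[(2E)-3,7-dimethylocta-2,6-dien-1-yl]-2-hydroxy-4-methoxyphenyl}-3-[4-(oxan-2-yloxy)phenyl]prop-2-en-1-one (racemic) | COc1ccc(C(=O)/C=C/c2ccc(OC3CCCCO3)cc2)c(O)c1C/C=C(\C)CCC=C(C)C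
A1 | alternative 1 | 1-(2-hydroxy-4-methoxyphenyl)ethan-1-one | CC(=O)c1ccc(OC)cc1O
A2 | alternative 1 | 1-(2-{[(2E)-3,7-dimethylocta-2,6-dien-1-yl]oxy}-4-methoxyphenyl)ethan-1-one | CC(=O)c1ccc(OC)cc1OC/C=C(\C)CCC=C(C)C
A3 | alternative 1 | 1-[3-(3,7-dimethylocta-1,6-dien-3-yl)-2-hydroxy-4-methoxyphenyl]ethan-1-one (racemic) | CC(=O)c1ccc(OC)c(C(C)(C=C)CCC=C(C)C)c1O
A4 | alternative 2 | 1,3-bis(methoxymethoxy)benzene | COCOc1cccc(OCOC)c1
A5 | alternative 2 | 2-[(2E)-3,7-dimethylocta-2,6-dien-1-yl]-1,3-bis(methoxymethoxy)benzene | COCOc1cccc(OCOC)c1C/C=C(\C)CCC=C(C)C
A6 | alternative 2 | 1-{3-[(2E)-3,7-dimethylocta-2,6-dien-1-yl]-2,4-bis(methoxymethoxy)phenyl}ethan-1-one | CC(=O)c1ccc(OCOC)c(C/C=C(\C)CCC=C(C)C)c1OCOC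
A7 | alternative 3 | (4E)-1-methoxy-5,9-dimethyldeca-4,8-dien-1-yne | COC#CC/C=C(\C)CCC=C(C)C
A8 | alternative 3 | 4-acetylcyclobut-2-en-1-one | CC(=O)C1C=CC1=O
A9 | alternative 3 | 6-methyl-2H-pyran-2-one | CC1=CC=CC(=O)O1
```
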